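At early times the elm run loses substrate faster than it makes product: by 4.00 h, free substrate reads 39.8% and product 8.9%.

| flask | substrate | partner | free catalyst | remark | time |
|---|---|---|---|---|---|
| elm | 0.050 M | 0.050 M | 4.1 mM | run made earlier |  |
| maple | 0.050 M | 0.11 M | 4.1 mM | run made earlier |  |
| cedar | 0.050 M | 0.075 M | 2 mM | run made earlier |  |
| Tuesday's | 0.050 M | 0.0750 M | 4.1 mM |  | 40 h |
| Wednesday's | 0.050 M | 0.0750 M | 4.1 mM |  | 50 h |

- elm (time / h: catalyst intermediate D / %, substrate / %, product / %): 2.00: 0, 52.3, 2.9; 4.00: 0.6, 39.8, 8.9; 6.00: 1.8, 39.1, 14.4; 12.0: 0.4, 32.6, 27.1; 25.0: 0.1, 23.3, 48.6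
- maple (time / h: catalyst intermediate D / %, substrate / %, product / %): 2.00: 0.5, 53.0, 5.4; 4.00: 0, 40.1, 10.0; 6.00: 0, 38.0, 13.8; 12.0: 0.4, 31.5, 30.9; 25.0: 0, 19.5, 52.9
- cedar (time / h: catalyst intermediate D / %, substrate / %, product / %): 2.00: 0, 54.6, 1.3; 6.00: 1.5, 41.2, 9.1; 12.0: 0, 38.3, 14.1; 15.0: 0.7, 36.8, 19.2; 25.0: 0, 31.6, 30.7

(each reading ± 1 percentage point)

* which of these there is most of at the end, counted by the substrate in it, Tuesday's (substrate / catalyst intermediate D / product)
* which of these there is most of at the end, counted by the substrate in it, Wednesday's (substrate / catalyst intermediate D / product)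
* the largest of these amounts at the end, in percent of the substrate charged, Tuesday's
* the largest of these amounts at the end, in percent of the substrate charged, Wednesday's

- a reading of substrate is of its free form alone

In elm, the balance of substrate lacks 50.7% of the charge at that time, once catalyst intermediate D is counted. The catalyst charge is 8.20% of the substrate, so it cannot hold that gap, and an unseen pool of substrate must exist. In elm, the pool read against free substrate is 1.27 then and 1.20 at 25.0 h, so the two fall together.

The reckoning therefore follows U, the share of the charge not yet product, and takes a pseudo-first-order constant k = ln(1/U)/t. The last readings give 0.0266 h⁻¹ for elm and 0.0301 h⁻¹ for maple. A straight line in partner between them gives 0.0281 h⁻¹ for Tuesday's flask, hence 67.5% product.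

That assumed line is the weak link, and cedar replaces it, because cedar holds Tuesday's partner. With half the catalyst, cedar has the constant 0.0147 h⁻¹, half the value reckoned for Tuesday's flask. So k is divided by the catalyst charge, giving the constant per catalyst, κ, 7.33 L mol⁻¹ h⁻¹. Then the reckoning gives 70.0% product for Tuesday's flask and 77.8% for Wednesday's, and in each, product exceeds everything else together.

The forecast also names product for both flasks, but with lower amounts: 66% and 73%, “Allowing for slight slowing”.

The flasks give product, at 70.2% on Tuesday's and 78.7% on Wednesday's, the latter 5.7 percentage points above the forecast.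

    partner + free catalyst → catalyst intermediate A (k = 47.4 L mol⁻¹ h⁻¹)
    catalyst intermediate A → by-product + catalyst intermediate B (k = 3.11 h⁻¹)
    catalyst intermediate B → catalyst intermediate C (k = 4.49 h⁻¹)
    substrate + catalyst intermediate C ⇌ catalyst intermediate D (K = 2.50 L mol⁻¹, k = 556 L mol⁻¹ h⁻¹)
    catalyst intermediate D → free catalyst + product (k = 9.09 h⁻¹)
    substrate ⇌ dormant form (K = 1.17, k = 0.463 h⁻¹)

Read back from these results, κ is 7.37 L mol⁻¹ h⁻¹ for Tuesday's flask and 7.55 L mol⁻¹ h⁻¹ for Wednesday's, against 7.33 L mol⁻¹ h⁻¹ from cedar. The neighbouring flask is Tuesday's flask with 0.0010 M of free catalyst. With κ, the reckoning gives that neighbour 25.4% product at 40 h, and dividing what remains by one plus the pool reading 1.20 leaves 33.9% free substrate, so substrate there exceeds product. The neighbouring flask holds 34.5% substrate and 24.4% product.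

(The numbers in the tables are calculated on assumed constants.)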